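The α-methylene-γ-butyrolactone (ring O6–C6–C7–C11–C12, exocyclic C13) is a 2-substituted acrylate spanning C7 and O6. It is therefore cut to a C7 ethynyl group (C11≡C13), carbon monoxide (C12) and the free C6 hydroxyl. One palladium-catalysed cyclocarbonylation forms C11–C12 and C12–O6 and closes this ring on the finished ten-membered carbocycle, with the C9 angelate in place. Precursor 35 is the (1(10)Z,4E)-cyclodecadiene whose only free hydroxyl is O6–H; propargylic O7 and homopropargylic O8 are silyl ethers. L-Arabinose supplies C5–C9, C7 is set by alkynylation of a furanos-3-ulose, and the carbocycle is closed at C9–C10.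

Key step: step 21

Assumption: the target SMILES reads as (6S,7S,8S,9R) with H6 and O7 on the same face (cis-fused lactone). Germacrane numbering is used throughout, and sugar C1, C2, C3, C4, C5 become C9, C8, C7, C6, C5.

Step 1
Reactants: 1 L-arabinose
Product: 2 5-O-(tert-butyldiphenylsilyl)-L-arabinofuranose (anomer mixture)
Conditions: TBDPSCl (1.05 equiv), imidazole, DMF, 0 °C to rt
Reagents that add atoms: tert-butyl(chloro)diphenylsilane, CC(C)(C)[Si](Cl)(c1ccccc1)c1ccccc1
Why: Selective O-silylation, in which the bulky chlorosilane reacts only with the primary hydroxyl exposed by the furanose tautomer, so the pyranose–furanose equilibrium is drained and the five-membered ring is locked.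

Step 2
Reactants: 2 5-O-(tert-butyldiphenylsilyl)-L-arabinofuranose
Product: 3 5-O-(tert-butyldiphenylsilyl)-1,2-O-isopropylidene-β-L-arabinofuranose
Conditions: 2,2-dimethoxypropane, camphorsulfonic acid (cat.), acetone, rt
Reagents that add atoms: 2,2-dimethoxypropane, COC(C)(C)OC
Why: Acid-catalysed transacetalisation, in which O1/O2 of the β-anomer is the only cis-diol (O2/O3 are trans), so O3–H (the future C7 oxygen) is left as the single free hydroxyl.

Step 3
Reactants: 3 5-O-(tert-butyldiphenylsilyl)-1,2-O-isopropylidene-β-L-arabinofuranose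
Product: 4 5-O-(tert-butyldiphenylsilyl)-1,2-O-isopropylidene-β-L-threo-pentofuranos-3-ulose
Conditions: Dess–Martin periodinane, CH2Cl2, 0 °C to rt
Reagents that add atoms: none
Why: Dess–Martin oxidation converts the hindered secondary carbinol into the C7 ketone under near-neutral conditions that spare the acetonide and the silyl ether and do not enolise C6 or C8.

Step 4
Reactants: 4 5-O-(tert-butyldiphenylsilyl)-1,2-O-isopropylidene-β-L-threo-pentofuranos-3-ulose; 5 (trimethylsilyl)acetylene
Product: 7 5-O-(tert-butyldiphenylsilyl)-1,2-O-isopropylidene-3-C-[(trimethylsilyl)ethynyl]-β-L-lyxofuranose, via lithium (trimethylsilyl)acetylide 6 (not isolated)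
Conditions: 5, n-BuLi, THF, −78 °C; then 4, −78 °C; H2O quench
Reagents that add atoms: none
Why: 1,2-Addition of a lithium acetylide, in which the acetonide and the C5 side chain both shield one face of the bicycle, so the nucleophile enters from the open convex face and O7 ends cis to O8 and C5 (lyxo), which is the C7 configuration of the target.

Step 5
Reactants: 7 5-O-(tert-butyldiphenylsilyl)-1,2-O-isopropylidene-3-C-[(trimethylsilyl)ethynyl]-β-L-lyxofuranose
Product: 8 1,2-O-isopropylidene-3-C-[(trimethylsilyl)ethynyl]-β-L-lyxofuranose (3,5-diol)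
Conditions: HF·pyridine, pyridine, THF, 0 °C to rt
Reagents that add atoms: none
Why: O-Desilylation with acidic fluoride cleaves the primary O–Si bond, while the acetonide stays and the C(sp)–SiMe3 bond stays because it needs basic fluoride or alkoxide.

Step 6
Reactants: 8 1,2-O-isopropylidene-3-C-[(trimethylsilyl)ethynyl]-β-L-lyxofuranose
Product: 9 1,2-O-isopropylidene-3,5-bis-O-(triethylsilyl)-3-C-[(trimethylsilyl)ethynyl]-β-L-lyxofuranose
Conditions: TESOTf (2.5 equiv), 2,6-lutidine, CH2Cl2, −78 to 0 °C
Reagents that add atoms: triethylsilyl trifluoromethanesulfonate, CC[Si](CC)(CC)OS(=O)(=O)C(F)(F)F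
Why: Silyl triflate silylation is strong enough for the tertiary propargylic O7–H, which must be masked so that it cannot enter a propargyl Claisen rearrangement in step 9, and the primary TES ether is the handle for step 7.

Step 7
Reactants: 9 1,2-O-isopropylidene-3,5-bis-O-(triethylsilyl)-3-C-[(trimethylsilyl)ethynyl]-β-L-lyxofuranose
Product: 10 1,2-O-isopropylidene-3-O-(triethylsilyl)-3-C-[(trimethylsilyl)ethynyl]-β-L-lyxo-pentodialdo-1,4-furanose (C5 aldehyde)
Conditions: (COCl)2, DMSO, CH2Cl2, −78 to −40 °C; Et3N, −78 to 0 °C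
Reagents that add atoms: none
Why: Swern oxidation applied directly to a silyl ether, in which the chlorosulfonium salt attacks only the unhindered primary O–SiEt3 group, so the aldehyde forms in one operation, the tertiary TES ether stays and the low temperature keeps C6 from epimerising.

Step 8
Reactants: 10 C5 aldehyde; 11 isopropenylmagnesium bromide
Product: 12 C5 isopropenyl carbinol of the lyxofuranose acetonide (both C5 epimers; O7-TES; silylalkyne)
Conditions: 11, THF, −78 °C
Reagents that add atoms: none
Why: Grignard 1,2-addition brings in C4, C15 and C3, and the new C5 carbinol centre needs no control because it becomes sp2 in step 9.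

Step 9
Reactants: 12 C5 isopropenyl carbinol; 13 triethyl orthoacetate
Product: 16 ethyl (E)-4-methyl-5-(furanos-4-yl)pent-4-enoate (C1 ester with 4E alkene on the lyxofuranose acetonide), via mixed orthoester 14 (not isolated), via ketene acetal 15 (not isolated)
Conditions: 13 (excess), EtCO2H (cat.), xylene, 140 °C, EtOH distilled off
Reagents that add atoms: none
Why: Johnson–Claisen rearrangement forms C2–C3 through a chair transition state with the bulky furanosyl group equatorial, so either C5 epimer gives the 4E trisubstituted alkene.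

Step 10
Reactants: 16 ethyl (E)-ester
Product: 17 (E)-4-methyl-5-(furanos-4-yl)pent-4-enal (C1 aldehyde)
Conditions: i-Bu2AlH (1.05 equiv), CH2Cl2, −78 °C; aqueous work-up
Reagents that add atoms: none
Why: Partial ester reduction works because the tetrahedral aluminium hemiacetal is stable at −78 °C and releases the aldehyde only on work-up.

Step 11
Reactants: 17 C1 aldehyde; 18 ethyltriphenylphosphonium iodide
Product: 22 lyxofuranose acetonide bearing the (1E,5Z)-6-iodo-2-methylhepta-1,5-dien-1-yl chain at C6 (O7-TES; silylalkyne), via ethylidenetriphenylphosphorane 19 (not isolated), via (1-iodoethyl)triphenylphosphonium iodide 20 (not isolated), via (1-iodoethylidene)triphenylphosphorane 21 (not isolated)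
Conditions: 18, n-BuLi, THF, 0 °C; I2, −78 °C; NaN(SiMe3)2, −20 °C; then 17, −78 °C
Reagents that add atoms: iodine, II
Why: Stork–Zhao-type Wittig olefination, in which the non-stabilised α-iodo ylide reacts under kinetic control through the cis-oxaphosphetane, so iodine ends cis to C2, which is the geometry needed for the Z C1=C10 alkene.

Step 12
Reactants: 22 alkenyl iodide acetonide
Product: 23 C9 lactol 7,8-diol (hemiacetal to O6; anomer mixture; silylalkyne; dienyl iodide chain)
Conditions: 2 M aq. HCl, THF, 45 °C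
Reagents that add atoms: water, O
Why: Acid-catalysed acetal hydrolysis through the anomeric oxocarbenium ion frees C9 as the lactol and O8–H, the TES ether falls off at the same time, and dilute aqueous acid is too weak to protonate the trisubstituted alkene or the alkenyl iodide.

Step 13
Reactants: 23 C9 lactol 7,8-diol
Product: 24 γ-lactone 7,8-diol (C9 carbonyl; O6 as ring oxygen)
Conditions: TEMPO (cat.), PhI(OAc)2, CH2Cl2, rt
Reagents that add atoms: none
Why: Oxoammonium (TEMPO) oxidation takes the lactol C–H much faster than the hindered secondary C8 carbinol, so O6 stays locked in the ring while O8–H and O7–H can be told apart.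

Step 14
Reactants: 24 γ-lactone 7,8-diol
Product: 25 O8-TBS γ-lactone (O7–H free)
Conditions: TBSOTf (1.1 equiv), 2,6-lutidine, CH2Cl2, −78 to −40 °C
Reagents that add atoms: tert-butyldimethylsilyl trifluoromethanesulfonate, CC(C)(C)[Si](C)(C)OS(=O)(=O)C(F)(F)F
Why: Selective silylation, in which one equivalent of triflate at low temperature takes the secondary O8–H and leaves the tertiary O7–H, and O8 receives a group of its own because O6 is still the ring oxygen.

Step 15
Reactants: 25 O8-TBS γ-lactone
Product: 26 open-chain 6,7,9-triol (O8-TBS)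
Conditions: LiBH4, THF, 0 °C to rt
Reagents that add atoms: none
Why: Borohydride reduction opens the lactone irreversibly to the C9 primary alcohol and free O6–H without touching the alkenyl iodide, the silylalkyne or the TBS ether.

Step 16
Reactants: 26 open-chain 6,7,9-triol
Product: 27 6,7,9-tris-O-TES 8-O-TBS ether
Conditions: TESOTf (4 equiv), 2,6-lutidine, CH2Cl2, 0 °C to rt
Reagents that add atoms: triethylsilyl trifluoromethanesulfonate, CC[Si](CC)(CC)OS(=O)(=O)C(F)(F)F
Why: Exhaustive triflate silylation puts the more labile TES group on O6, O7 and O9, one grade below the TBS ether on O8.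

Step 17
Reactants: 27 6,7,9-tris-O-TES 8-O-TBS ether
Product: 28 C9 aldehyde (O6-TES; O7-TES; O8-TBS; Z alkenyl iodide)
Conditions: (COCl)2, DMSO, CH2Cl2, −78 to −40 °C; Et3N, −78 to 0 °C
Reagents that add atoms: none
Why: Swern oxidation of the primary TES ether alone, because the secondary, tertiary and TBS ethers are too hindered for the chlorosulfonium salt, gives the open-chain aldehyde with O6 already blocked so that it cannot fall back to a lactol.

Step 18
Reactants: 28 C9 aldehyde
Product: 30 (1(10)Z,4E,9R)-ten-membered C9 alcohol (O6-TES; O7-TES; O8-TBS; C7 silylalkyne), via alkenylchromium dichloride 29 (not isolated)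
Conditions: CrCl2 (12 equiv), NiCl2 (0.1 equiv), DMSO–THF, rt, slow addition to 2 mM
Reagents that add atoms: none
Why: Nozaki–Hiyama–Kishi ring closure, in which zerovalent nickel inserts into C10–I with retention of the Z geometry, transfer to chromium gives 29 that adds only to the aldehyde, and C9 should be set by Felkin–Anh attack anti to the fully substituted C7, which places O9 syn to O8 (9R).

Step 19
Reactants: 30 ten-membered C9 alcohol; 31 angelic acid
Product: 33 C9 angelate (O6-TES; O7-TES; O8-TBS; silylalkyne), via angelic 2,4,6-trichlorobenzoic anhydride 32 (not isolated)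
Conditions: 31, 2,4,6-trichlorobenzoyl chloride, Et3N, toluene, rt; then 30, 80 °C
Reagents that add atoms: none
Why: Yamaguchi-type mixed-anhydride acylation without a nucleophilic catalyst transfers the angeloyl group to the only free hydroxyl and avoids the addition–elimination path that turns angelates into tiglates.

Step 20
Reactants: 33 C9 angelate
Product: 35 ten-membered 7-ethynyl C6 alcohol (O6–H free; O7-TES; O8-TBS; C9 angelate), via O6-triethylsilyl terminal alkyne 34 (not isolated)
Conditions: K2CO3 (0.2 equiv), MeOH, 0 °C; then PPTS (0.6 equiv), 0 °C to rt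
Reagents that add atoms: none
Why: Base-catalysed protiodesilylation of the alkynylsilane, followed in the same methanol by mild acid solvolysis, removes the secondary allylic O6-TES ether, while the tertiary O7-TES ether, the TBS ether and the hindered conjugated angelate react much more slowly.

Step 21
Reactants: 35 ten-membered 7-ethynyl C6 alcohol; 36 carbon monoxide
Product: 37 target as its O7-TES O8-TBS bis-silyl ether
Conditions: Pd(OAc)2 (10 mol %), 2-(diphenylphosphino)pyridine (40 mol %), MeSO3H (20 mol %), CO (20 bar), CH2Cl2, 40 °C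
Reagents that add atoms: none
Why: Protonation of the zerovalent palladium–pyridylphosphine complex gives a cationic divalent palladium hydride that adds syn across C11≡C13 with palladium on internal C11 and hydrogen on C13; CO then inserts into C11–Pd (bond C11–C12), and O6–H attacks the acyl carbon (bond C12–O6), releasing zerovalent palladium and a proton that re-form the hydride. The closest known reaction type is the palladium-catalysed cyclocarbonylation (intramolecular Markovnikov hydroalkoxycarbonylation) of but-3-yn-1-ols to α-methylene-γ-butyrolactones. The one new ring, the five-membered lactone O6–C6–C7–C11–C12, closes by 5-exo-trig acyl substitution of O6 at C12 and is cis-fused because O6 and C11 can adopt a small dihedral angle about C6–C7 of the ten-membered ring. No stereocentre is created, and C6 to C9 are not touched. The step needs O6 to be the only nucleophile, which is secured by silyl ethers on O7 and O8, so that neither a four-membered lactone, nor a C8 lactone, nor ionisation of the propargylic C7–O bond to an allenylpalladium can compete. It also needs the alkyne to be the only reacting π-system, which holds because the trisubstituted ring and angelate alkenes insert far more slowly than a terminal alkyne, and because a hydride catalyst working at 40 °C leaves little free zerovalent palladium to ionise the allylic C9 angelate or the allylic C6–O bond.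

Step 22
Reactants: 37 bis-silyl lactone
Product: 38 (1(10)Z,4E,6S,7S,8S,9R)-9-angeloyloxy-7,8-dihydroxygermacra-1(10),4,11(13)-trien-12,6-olide (target CNP0303917.1)
Conditions: HF·pyridine, pyridine, THF, 0 °C to rt
Reagents that add atoms: none
Why: Buffered HF·pyridine cleaves both silyl ethers under weakly acidic conditions that form no alkoxide, which avoids angelate migration from O9 to O8, translactonisation to O8 and base damage to the β-hydroxy-α-methylene lactone.

Compound list

1 | L-arabinose | O=C[C@H](O)[C@@H](O)[C@@H](O)CO | starting material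
2 | 5-O-(tert-butyldiphenylsilyl)-L-arabinofuranose (anomer mixture) | CC(C)(C)[Si](c1ccccc1)(c1ccccc1)OC[C@@H]1OC(O)[C@H](O)[C@H]1O | intermediate
3 | 5-O-(tert-butyldiphenylsilyl)-1,2-O-isopropylidene-β-L-arabinofuranose | CC(C)(C)[Si](c1ccccc1)(c1ccccc1)OC[C@@H]1O[C@@H]2OC(C)(C)O[C@@H]2[C@H]1O | intermediate
4 | 5-O-(tert-butyldiphenylsilyl)-1,2-O-isopropylidene-β-L-threo-pentofuranos-3-ulose | CC(C)(C)[Si](c1ccccc1)(c1ccccc1)OC[C@@H]1O[C@@H]2OC(C)(C)O[C@@H]2C1=O | intermediate
5 | (trimethylsilyl)acetylene | C#C[Si](C)(C)C | starting material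
6 | lithium (trimethylsilyl)acetylide | [Li]C#C[Si](C)(C)C | intermediate
7 | 5-O-(tert-butyldiphenylsilyl)-1,2-O-isopropylidene-3-C-[(trimethylsilyl)ethynyl]-β-L-lyxofuranose | CC(C)(C)[Si](c1ccccc1)(c1ccccc1)OC[C@@H]1O[C@@H]2OC(C)(C)O[C@@H]2[C@@]1(O)C#C[Si](C)(C)C | intermediate
8 | 1,2-O-isopropylidene-3-C-[(trimethylsilyl)ethynyl]-β-L-lyxofuranose | OC[C@@H]1O[C@@H]2OC(C)(C)O[C@@H]2[C@@]1(O)C#C[Si](C)(C)C | intermediate
9 | 1,2-O-isopropylidene-3,5-bis-O-(triethylsilyl)-3-C-[(trimethylsilyl)ethynyl]-β-L-lyxofuranose | CC[Si](CC)(CC)OC[C@@H]1O[C@@H]2OC(C)(C)O[C@@H]2[C@@]1(O[Si](CC)(CC)CC)C#C[Si](C)(C)C | intermediate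
10 | C5 aldehyde (L-lyxo-pentodialdo-1,4-furanose acetonide, O7-TES, silylalkyne) | O=C[C@@H]1O[C@@H]2OC(C)(C)O[C@@H]2[C@@]1(O[Si](CC)(CC)CC)C#C[Si](C)(C)C | intermediate
11 | isopropenylmagnesium bromide | CC(=C)[Mg]Br | starting material
12 | C5 isopropenyl carbinol (both C5 epimers) | C=C(C)C(O)[C@@H]1O[C@@H]2OC(C)(C)O[C@@H]2[C@@]1(O[Si](CC)(CC)CC)C#C[Si](C)(C)C | intermediate
13 | triethyl orthoacetate | CCOC(C)(OCC)OCC | starting material
14 | mixed orthoester of 12 | C=C(C)C(OC(C)(OCC)OCC)[C@@H]1O[C@@H]2OC(C)(C)O[C@@H]2[C@@]1(O[Si](CC)(CC)CC)C#C[Si](C)(C)C | intermediate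
15 | ketene acetal of 12 | C=C(C)C(OC(=C)OCC)[C@@H]1O[C@@H]2OC(C)(C)O[C@@H]2[C@@]1(O[Si](CC)(CC)CC)C#C[Si](C)(C)C | intermediate
16 | ethyl (E)-4-methyl-5-(furanos-4-yl)pent-4-enoate (C1 ester, 4E) | CCOC(=O)CC/C(C)=C/[C@@H]1O[C@@H]2OC(C)(C)O[C@@H]2[C@@]1(O[Si](CC)(CC)CC)C#C[Si](C)(C)C | intermediate
17 | (E)-4-methyl-5-(furanos-4-yl)pent-4-enal (C1 aldehyde) | O=CCC/C(C)=C/[C@@H]1O[C@@H]2OC(C)(C)O[C@@H]2[C@@]1(O[Si](CC)(CC)CC)C#C[Si](C)(C)C | intermediate
18 | ethyltriphenylphosphonium iodide | CC[P+](c1ccccc1)(c1ccccc1)c1ccccc1.[I-] | starting material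
19 | ethylidenetriphenylphosphorane | CC=P(c1ccccc1)(c1ccccc1)c1ccccc1 | intermediate
20 | (1-iodoethyl)triphenylphosphonium iodide | CC(I)[P+](c1ccccc1)(c1ccccc1)c1ccccc1.[I-] | intermediate
21 | (1-iodoethylidene)triphenylphosphorane | CC(I)=P(c1ccccc1)(c1ccccc1)c1ccccc1 | intermediate
22 | lyxofuranose acetonide with (1E,5Z)-6-iodo-2-methylhepta-1,5-dien-1-yl chain at C6 | C/C(I)=C/CC/C(C)=C/[C@@H]1O[C@@H]2OC(C)(C)O[C@@H]2[C@@]1(O[Si](CC)(CC)CC)C#C[Si](C)(C)C | intermediate
23 | C9 lactol 7,8-diol (anomer mixture) | C/C(I)=C/CC/C(C)=C/[C@@H]1OC(O)[C@H](O)[C@@]1(O)C#C[Si](C)(C)C | intermediate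
24 | γ-lactone 7,8-diol | C/C(I)=C/CC/C(C)=C/[C@@H]1OC(=O)[C@H](O)[C@@]1(O)C#C[Si](C)(C)C | intermediate
25 | O8-TBS γ-lactone | C/C(I)=C/CC/C(C)=C/[C@@H]1OC(=O)[C@H](O[Si](C)(C)C(C)(C)C)[C@@]1(O)C#C[Si](C)(C)C | intermediate
26 | open-chain 6,7,9-triol (O8-TBS) | C/C(I)=C/CC/C(C)=C/[C@H](O)[C@](O)(C#C[Si](C)(C)C)[C@@H](O[Si](C)(C)C(C)(C)C)CO | intermediate
27 | 6,7,9-tris-O-TES 8-O-TBS ether | C/C(I)=C/CC/C(C)=C/[C@H](O[Si](CC)(CC)CC)[C@](O[Si](CC)(CC)CC)(C#C[Si](C)(C)C)[C@@H](O[Si](C)(C)C(C)(C)C)CO[Si](CC)(CC)CC | intermediate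
28 | C9 aldehyde | C/C(I)=C/CC/C(C)=C/[C@H](O[Si](CC)(CC)CC)[C@](O[Si](CC)(CC)CC)(C#C[Si](C)(C)C)[C@@H](O[Si](C)(C)C(C)(C)C)C=O | intermediate
29 | alkenylchromium dichloride of 28 | C/C([Cr](Cl)Cl)=C/CC/C(C)=C/[C@H](O[Si](CC)(CC)CC)[C@](O[Si](CC)(CC)CC)(C#C[Si](C)(C)C)[C@@H](O[Si](C)(C)C(C)(C)C)C=O | intermediate
30 | (1(10)Z,4E,9R)-ten-membered C9 alcohol | CC[Si](CC)(CC)O[C@H]1/C=C(\C)CC/C=C(/C)[C@@H](O)[C@H](O[Si](C)(C)C(C)(C)C)[C@@]1(O[Si](CC)(CC)CC)C#C[Si](C)(C)C | intermediate
31 | angelic acid | C/C=C(/C)C(=O)O | starting material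
32 | angelic 2,4,6-trichlorobenzoic anhydride | C/C=C(/C)C(=O)OC(=O)c1c(Cl)cc(Cl)cc1Cl | intermediate
33 | C9 angelate (O6-TES, O7-TES, O8-TBS, silylalkyne) | CC[Si](CC)(CC)O[C@H]1/C=C(\C)CC/C=C(/C)[C@@H](OC(=O)/C(C)=C\C)[C@H](O[Si](C)(C)C(C)(C)C)[C@@]1(O[Si](CC)(CC)CC)C#C[Si](C)(C)C | intermediate
34 | O6-triethylsilyl terminal alkyne | CC[Si](CC)(CC)O[C@H]1/C=C(\C)CC/C=C(/C)[C@@H](OC(=O)/C(C)=C\C)[C@H](O[Si](C)(C)C(C)(C)C)[C@@]1(O[Si](CC)(CC)CC)C#C | intermediate
35 | ten-membered 7-ethynyl C6 alcohol (O7-TES, O8-TBS, C9 angelate) | O[C@H]1/C=C(\C)CC/C=C(/C)[C@@H](OC(=O)/C(C)=C\C)[C@H](O[Si](C)(C)C(C)(C)C)[C@@]1(O[Si](CC)(CC)CC)C#C | intermediate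
36 | carbon monoxide | [C-]#[O+] | starting material
37 | target as O7-TES O8-TBS bis-silyl ether | C=C1C(=O)O[C@H]2/C=C(\C)CC/C=C(/C)[C@@H](OC(=O)/C(C)=C\C)[C@H](O[Si](C)(C)C(C)(C)C)[C@@]12O[Si](CC)(CC)CC | intermediate
38 | CNP0303917.1 | C=C1C(=O)O[C@H]2/C=C(\C)CC/C=C(/C)[C@@H](OC(=O)/C(C)=C\C)[C@H](O)[C@@]12O | target

Total step count: 22. Longest linear sequence: 22 steps, from L-arabinose 1.

Steps most likely to fail

Step 21. Hydropalladation may be slow, or may turn towards the terminal carbon, because C11 sits next to the fully substituted, silyloxy-bearing C7. The catalyst may also decay to palladium metal before it turns over. The fallback sets out from 35 and comes back at 37. It separates the regiochemical decision from the carbonylation. Hydrostannation with Bu3SnH catalysed by Mo(CO)3(CNtBu)3 places tin on the carbon next to the propargylic oxygen and gives the C11 tributylstannyl alkene F1. Iodine at −78 °C converts it into the C11 iodoalkene F2. Pd(PPh3)4, CO (1 atm) and Et3N in THF at 40 °C then close the lactone by oxidative addition into C11–I, CO insertion and capture of the acyl complex by O6–H.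

Step 18. Facial selectivity at the C9 aldehyde may be poor, since attack anti to C7 competes with attack anti to the C8 silyloxy group. Oligomerisation also competes with closure of the strained ring. The fallback sets out from 28 and comes back at 30. The ring is closed without regard to C9, and the (9S)-alcohol F3, alone or mixed with 30, is oxidised with Dess–Martin periodinane to the C9 enone F4. C9 is then set by 1,2-reduction with NaBH4 and CeCl3·7H2O in MeOH at −78 °C. The hydride takes the trajectory that the carbon nucleophile had preferred, so the hydroxyl ends on the opposite face.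

Step 19. Acylation of the crowded O9–H may be sluggish, which invites prolonged heating and Z-to-E isomerisation of the angeloyl group. The fallback sets out from 30 and comes back at 33. The acid 2-[bis(2,2,2-trifluoroethoxy)phosphoryl]propanoic acid has no alkene to isomerise, so it can be coupled with EDC·HCl and DMAP to give the C9 phosphonopropanoate F5. A Still–Gennari olefination with KN(SiMe3)2, 18-crown-6 and acetaldehyde in THF at −78 °C then builds the Z alkene of the angelate on the ester.

Further compounds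

F1 | step 21 | C11 tributylstannyl alkene | O[C@H]1/C=C(\C)CC/C=C(/C)[C@@H](OC(=O)/C(C)=C\C)[C@H](O[Si](C)(C)C(C)(C)C)[C@@]1(O[Si](CC)(CC)CC)C(=C)[Sn](CCCC)(CCCC)CCCC
F2 | step 21 | C11 iodoalkene | O[C@H]1/C=C(\C)CC/C=C(/C)[C@@H](OC(=O)/C(C)=C\C)[C@H](O[Si](C)(C)C(C)(C)C)[C@@]1(O[Si](CC)(CC)CC)C(I)=C
F3 | step 18 | (9S)-alcohol | CC[Si](CC)(CC)O[C@H]1/C=C(\C)CC/C=C(/C)[C@H](O)[C@H](O[Si](C)(C)C(C)(C)C)[C@@]1(O[Si](CC)(CC)CC)C#C[Si](C)(C)C
F4 | step 18 | C9 enone | CC[Si](CC)(CC)O[C@H]1/C=C(\C)CC/C=C(/C)C(=O)[C@H](O[Si](C)(C)C(C)(C)C)[C@@]1(O[Si](CC)(CC)CC)C#C[Si](C)(C)C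
F5 | step 19 | C9 phosphonopropanoate | CC[Si](CC)(CC)O[C@H]1/C=C(\C)CC/C=C(/C)[C@@H](OC(=O)C(C)P(=O)(OCC(F)(F)F)OCC(F)(F)F)[C@H](O[Si](C)(C)C(C)(C)C)[C@@]1(O[Si](CC)(CC)CC)C#C[Si](C)(C)C
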